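**Assumptions:** 5,7-dihydroxychromone is bought as a catalogue compound. The target's stereocentre is (2S) by CIP analysis of the SMILES (O1 > aryl > C3 > H).

## Retrosynthetic overview

1. Target ⇐ (2S)-flavanone 5,7-diacetate by neutral deacetylation.
2. C2–C1' bond ⇐ enantioselective Pd(II)/PyOx conjugate arylation of 5,7-diacetoxychromone with a chromenylboronic acid. This dearomatises the γ-pyranone ring and sets C2 directly, with no chalcone intermediate.
3. Boronic acid ⇐ aryl bromide ⇐ DDQ oxidative cyclisation of symmetric 4-bromo-2,6-diprenylphenol (one prenyl becomes the pyran ring, the other stays).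
4. Diprenylphenol ⇐ 4-bromophenol + prenyl bromide.
5. Ring order: the A/C chromone bicycle is bought intact; the B-ring pyran (chromene) forms in step 2; the C ring reaches its saturated, stereodefined form in step 5.

## Route

**Step 1**
Reactants: 1, 4-bromophenol; 2, prenyl bromide (1-bromo-3-methylbut-2-ene, 2.2 equiv)
Product: 3, 4-bromo-2,6-bis(3-methylbut-2-en-1-yl)phenol (symmetric)
Conditions: NaH (2.2 equiv), toluene, 0 °C → rt, then 2, rt → 50 °C
Reagents that add atoms: prenyl bromide, CC(C)=CCBr
Why: Sodium phenoxide in a non-polar solvent reacts as a tight ion pair and undergoes ortho-C-alkylation (phenoxide C-allylation), and with the para position blocked by Br both ortho positions are prenylated in turn.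

**Step 2**
Reactants: 3, 4-bromo-2,6-diprenylphenol
Product: 4, 6-bromo-2,2-dimethyl-8-(3-methylbut-2-en-1-yl)-2H-chromene
Conditions: DDQ (1.1 equiv), benzene, reflux
Reagents that add atoms: none
Why: DDQ dehydrogenation of an o-prenylphenol gives an o-quinone methide that closes by oxa-6π electrocyclisation to the 2,2-dimethylchromene; with only one phenolic oxygen, exactly one of the two equivalent prenyl groups can cyclise, so the symmetry is broken without over-reaction.

**Step 3**
Reactants: 4, 6-bromo-2,2-dimethyl-8-prenyl-2H-chromene; 5, triisopropyl borate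
Product: 6, [2,2-dimethyl-8-(3-methylbut-2-en-1-yl)-2H-chromen-6-yl]boronic acid
Conditions: n-BuLi (1.1 equiv), THF, −78 °C; B(OiPr)3, −78 °C → rt; aq. NH4Cl
Reagents that add atoms: triisopropyl borate, CC(C)OB(OC(C)C)OC(C)C; water, O (hydrolysis of the borate ester)
Why: Br–Li exchange at −78 °C is much faster than allylic or benzylic deprotonation, and borate trapping with hydrolysis gives the boronic acid (lithiation–borylation).

**Step 4**
Reactants: 7, 5,7-dihydroxy-4H-chromen-4-one; 8, acetic anhydride
Product: 9, 4-oxo-4H-chromene-5,7-diyl diacetate (5,7-diacetoxychromone)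
Conditions: Ac2O (3 equiv), pyridine, DMAP (cat.), rt
Reagents that add atoms: acetic anhydride, CC(=O)OC(C)=O
Why: DMAP-catalysed O-acylation caps both phenols, including the chelated 5-OH, which removes the Pd-chelating 5-hydroxy-4-keto motif and makes the pyranone a better Michael acceptor.

**Step 5 (key step)**
Reactants: 9, 5,7-diacetoxychromone; 6, chromenylboronic acid (2 equiv)
Product: 10, (2S)-2-[2,2-dimethyl-8-(3-methylbut-2-en-1-yl)-2H-chromen-6-yl]-4-oxochromane-5,7-diyl diacetate
Conditions: Pd(OCOCF3)2 (10 mol%), (R)-t-BuPyOx (12 mol%), NH4PF6 (30 mol%), H2O (5 equiv), ClCH2CH2Cl, 60 °C, air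
Reagents that add atoms: none (C3–H comes from water)
Why: Pd(II)/PyOx-catalysed asymmetric conjugate addition of an arylboronic acid to a chromone: transmetalation, enantio-determining insertion of C2=C3 into Ar–Pd on the face selected by the ligand's tert-butyl group, then protonolysis of the Pd enolate, which dearomatises the pyranone and creates the (2S) centre in one step. The (R)-ligand is chosen by analogy with (S)-t-BuPyOx giving (R)-β-aryl ketones; this sense must be confirmed by CD on 10, and the other ligand enantiomer is equally available.

**Step 6**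
Reactants: 10, (2S)-flavanone 5,7-diacetate
Product: 11, (2S)-5,7-dihydroxy-2-[2,2-dimethyl-8-(3-methylbut-2-en-1-yl)-2H-chromen-6-yl]chroman-4-one (target)
Conditions: NH4OAc (10 equiv), MeOH/H2O 4:1, rt
Reagents that add atoms: none
Why: Near-neutral aminolysis/solvolysis of phenolic acetates frees both phenols without the strong base that racemises flavanones by retro-oxa-Michael ring opening (the B ring has no free 4'-OH to assist) and without the acid that could add to the prenyl or chromene olefins.

## Compound list

1 | 4-bromophenol | Oc1ccc(Br)cc1 | starting material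
2 | prenyl bromide | CC(C)=CCBr | starting material
3 | 4-bromo-2,6-bis(3-methylbut-2-en-1-yl)phenol | CC(C)=CCc1cc(Br)cc(CC=C(C)C)c1O | intermediate
4 | 6-bromo-2,2-dimethyl-8-(3-methylbut-2-en-1-yl)-2H-chromene | CC(C)=CCc1cc(Br)cc2c1OC(C)(C)C=C2 | intermediate
5 | triisopropyl borate | CC(C)OB(OC(C)C)OC(C)C | starting material
6 | [2,2-dimethyl-8-(3-methylbut-2-en-1-yl)-2H-chromen-6-yl]boronic acid | CC(C)=CCc1cc(B(O)O)cc2c1OC(C)(C)C=C2 | intermediate
7 | 5,7-dihydroxy-4H-chromen-4-one | O=c1ccoc2cc(O)cc(O)c12 | starting material
8 | acetic anhydride | CC(=O)OC(C)=O | starting material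
9 | 4-oxo-4H-chromene-5,7-diyl diacetate | CC(=O)Oc1cc(OC(C)=O)c2c(=O)ccoc2c1 | intermediate
10 | (2S)-2-[2,2-dimethyl-8-(3-methylbut-2-en-1-yl)-2H-chromen-6-yl]-4-oxochromane-5,7-diyl diacetate | CC(C)=CCc1cc([C@@H]2CC(=O)c3c(OC(C)=O)cc(OC(C)=O)cc3O2)cc2c1OC(C)(C)C=C2 | intermediate
11 | (2S)-5,7-dihydroxy-2-[2,2-dimethyl-8-(3-methylbut-2-en-1-yl)-2H-chromen-6-yl]chroman-4-one | CC(C)=CCc1cc([C@@H]2CC(=O)c3c(O)cc(O)cc3O2)cc2c1OC(C)(C)C=C2 | target

## Summary

Total steps: 6.
Longest linear sequence: 5 (steps 1 → 2 → 3 → 5 → 6); step 4 is a one-step side branch.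

Three steps most likely to fail:

1. **Step 5.** The 5,7-dioxygenated chromone may be a sluggish acceptor, the electron-rich boronic acid may protodeboronate, and Ar–Pd may engage the chromene olefin. Fallback: form the C ring by ring closure instead. Convert 4 to the aldehyde (n-BuLi, DMF), run a Claisen–Schmidt condensation with 2-hydroxy-4,6-bis(methoxymethoxy)acetophenone, cyclise the 2'-hydroxychalcone by asymmetric intramolecular oxa-Michael addition with a bifunctional cinchona-thiourea catalyst (or cyclise racemically and resolve by chiral HPLC), then remove the MOM groups.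
2. **Step 1.** Double ortho-C-prenylation competes with O-alkylation and dienone formation, so the yield may be low. Fallback: use halogenation and cross-coupling. Iodinate 4-bromophenol to 4-bromo-2,6-diiodophenol, then run a double Pd-catalysed prenylation at the C–I bonds (prenyl-Bpin or prenylSnBu3, α-selective), leaving C–Br intact, to reach 3.
3. **Step 2.** DDQ may over-oxidise the remaining prenyl group, or conversion may be poor on the bromophenol. Fallback: build the pyran by condensation instead of oxidation. Mono-prenylate 4-bromophenol to 4-bromo-2-prenylphenol, then annulate the free ortho position with 3-methylbut-2-enal (PhB(OH)2/AcOH, toluene, reflux; o-quinone methide/oxa-6π) to give 4.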